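Building the benzene ring last, from open-chain pieces, is the disconnection on which everything rests. The ring (numbered as a phenol: C1–OH, C2–chain, C3–H, C4–OMe, C5–H, C6–CH3) has OH and OMe para, two substituents flanking OH and two hydrogens flanking OMe, exactly what a Dötz benzannulation of a propenyl(methoxy)carbene chromium complex with a terminal alkyne delivers. One operation forms the C4–C3, C2–C1 and C1–C6 ring bonds, closes the ring and sets free phenol and methyl ether without arene protecting groups. Its precursor is the complete C1'–C16' chain as a terminal skipped enyne carrying both stereocentres (C5' silyl ether, C11' beside the free C12' ketone).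

Key step: step 18

Remarks on the chemistry (assumptions)
- Numbering: the side chain runs from C1' (benzylic) to C16', with methyl branches on C3', C7', C11' and C15'; the main chain therefore has sixteen carbons.
- A free C12' ketone cannot pass through the Me3Al and Grignard steps, so C12' is carried as a triethylsilyl-protected carbinol (both epimers, which converge on oxidation) and is oxidised directly before the key step; C5' is a tert-butyldimethylsilyl ether chosen to survive removal of the triethylsilyl group.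
- It is assumed that the (R)-configured phosphoric acid in step 11 directs the allenylboronate to the Re face of the enal, as in the related allylboration; the (S)-acid would be used if the sense proved opposite.

Step 1
Reactants: 1 (E)-1-bromoprop-1-ene; 2 chromium hexacarbonyl
Product: 5 pentacarbonyl[(2E)-1-methoxybut-2-en-1-ylidene]chromium, via (E)-prop-1-enyllithium 3 (not isolated), via lithium acylchromate 4 (not isolated)
Conditions: t-BuLi (2 equiv), Et2O, −78 °C; Cr(CO)6, Et2O, 0 °C → rt; Me3OBF4, CH2Cl2, 0 °C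
Reagents that add atoms: trimethyloxonium tetrafluoroborate, C[O+](C)C.F[B-](F)(F)F
Why: Fischer carbene synthesis: bromine–lithium exchange keeps the (E)-geometry, the alkenyllithium adds to a carbonyl ligand of Cr(CO)6 and the resulting acylchromate is methylated on oxygen by the hard oxonium salt.

Step 2
Reactants: 6 but-2-yn-1-ol
Product: 9 (E)-3-iodobut-2-en-1-ol, via aluminium alkoxide 7 (not isolated), via alkenylzirconocene 8 (not isolated)
Conditions: i-Bu2AlH (1 equiv), THF, 0 °C; Cp2Zr(H)Cl made from Cp2ZrCl2 and i-Bu2AlH, THF, 0 °C → rt; I2, −78 → 0 °C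
Reagents that add atoms: iodine, II
Why: Hydrozirconation is a syn addition that places zirconium on the methyl-bearing carbon, away from the bulky alkoxyalane, and iodinolysis with retention gives the (E)-alkenyl iodide.

Step 3
Reactants: 10 (S)-4-benzyl-3-propionyloxazolidin-2-one
Product: 12 (S)-4-benzyl-3-[(2R)-2-methylpent-4-enoyl]oxazolidin-2-one, via sodium (Z)-enolate 11 (not isolated)
Conditions: NaHMDS, THF, −78 °C; allyl iodide, −78 → −40 °C
Reagents that add atoms: allyl iodide, C=CCI
Why: Evans asymmetric alkylation: the chelated (Z)-enolate is allylated on the face opposite the benzyl group, which sets C11' as R.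

Step 4
Reactants: 12 (S)-4-benzyl-3-[(2R)-2-methylpent-4-enoyl]oxazolidin-2-one
Product: 13 (2R)-2-methylpent-4-en-1-ol
Conditions: LiBH4, MeOH (1 equiv), Et2O, 0 °C
Reagents that add atoms: none
Why: Reductive cleavage of the imide by borohydride attacks the exocyclic carbonyl, leaves the α-stereocentre untouched and returns the auxiliary; the volatile alcohol is concentrated with care.

Step 5
Reactants: 13 (2R)-2-methylpent-4-en-1-ol
Product: 14 (2R)-2-methylpent-4-enal
Conditions: Dess–Martin periodinane, NaHCO3, CH2Cl2, 0 °C → rt; used at once as a solution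
Reagents that add atoms: none
Why: Buffered Dess–Martin oxidation stops at the aldehyde under non-basic conditions that should not epimerise the α-centre.

Step 6
Reactants: 14 (2R)-2-methylpent-4-enal
Product: 15 2-[(2R)-pent-4-en-2-yl]oxirane
Conditions: Me3SI, n-BuLi, THF, −10 °C; then 14, −10 °C → rt
Reagents that add atoms: trimethylsulfonium iodide, C[S+](C)C.[I-]
Why: Corey–Chaykovsky epoxidation: the sulfonium ylide adds to the aldehyde faster than it enolises it and the betaine closes to the terminal epoxide; the new centre (C12') is not controlled and need not be, since it is oxidised in step 17.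

Step 7
Reactants: 15 2-[(2R)-pent-4-en-2-yl]oxirane
Product: 16 (4R)-4,8-dimethylnona-1,7-dien-5-ol
Conditions: 2-methylprop-1-enylmagnesium bromide, CuI (10 mol %), THF, −30 → 0 °C
Reagents that add atoms: 2-methylprop-1-enylmagnesium bromide, CC(C)=C[Mg]Br
Why: Copper-catalysed epoxide opening by the alkenyl Grignard reagent occurs at the unhindered CH2 and installs the prenyl unit with its alkene fixed in the β,γ-position, avoiding the regiochemical problem of prenyl-metal additions.

Step 8
Reactants: 16 (4R)-4,8-dimethylnona-1,7-dien-5-ol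
Product: 17 triethyl{[(4R)-4,8-dimethylnona-1,7-dien-5-yl]oxy}silane
Conditions: TESCl, imidazole, DMAP (cat.), DMF, rt
Reagents that add atoms: chlorotriethylsilane, CC[Si](Cl)(CC)CC
Why: Standard silylation of a secondary alcohol; the triethylsilyl ether masks the future ketone oxygen and can later be removed in the presence of a tert-butyldimethylsilyl ether.

Step 9
Reactants: 17 triethyl{[(4R)-4,8-dimethylnona-1,7-dien-5-yl]oxy}silane; 9 (E)-3-iodobut-2-en-1-ol
Product: 19 (2E,7R)-3,7,11-trimethyl-8-(triethylsilyloxy)dodeca-2,10-dien-1-ol, via B-alkyl-9-BBN 18 (not isolated)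
Conditions: 9-BBN, THF, 0 °C → rt; then 9, PdCl2(dppf) (5 mol %), AsPh3, aq. Cs2CO3, DMF, rt
Reagents that add atoms: none
Why: B-alkyl Suzuki–Miyaura coupling: 9-BBN hydroborates only the monosubstituted alkene at its terminus and the alkylborane couples with the alkenyl iodide with retention, which fixes the (E)-C6'=C7' alkene and forms the C7'–C8' bond.

Step 10
Reactants: 19 (2E,7R)-3,7,11-trimethyl-8-(triethylsilyloxy)dodeca-2,10-dien-1-ol
Product: 20 (2E,7R)-3,7,11-trimethyl-8-(triethylsilyloxy)dodeca-2,10-dienal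
Conditions: activated MnO2, CH2Cl2, rt
Reagents that add atoms: none
Why: MnO2 oxidises allylic alcohols selectively and should give the (E)-enal without touching the silyl ether or the isolated alkene.

Step 11
Reactants: 20 (2E,7R)-3,7,11-trimethyl-8-(triethylsilyloxy)dodeca-2,10-dienal
Product: 21 (4R,5E,10R)-6,10,14-trimethyl-11-(triethylsilyloxy)pentadeca-5,13-dien-1-yn-4-ol
Conditions: allenylboronic acid pinacol ester, (R)-TRIP [(R)-3,3'-bis(2,4,6-triisopropylphenyl)-1,1'-binaphthyl-2,2'-diyl hydrogen phosphate] (10 mol %), 4 Å MS, toluene, −20 °C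
Reagents that add atoms: allenylboronic acid pinacol ester, C=C=CB1OC(C)(C)C(C)(C)O1
Why: Chiral phosphoric acid-catalysed allenylboration (asymmetric propargylation): the acid activates the boronate in a closed six-membered SE2' transition state and the (R)-acid should expose the Re face of the enal, which sets C5' as R; the remote C11' and C12' centres exert no influence.

Step 12
Reactants: 21 (4R,5E,10R)-6,10,14-trimethyl-11-(triethylsilyloxy)pentadeca-5,13-dien-1-yn-4-ol
Product: 22 (4R,5E,10R)-4-(tert-butyldimethylsilyloxy)-6,10,14-trimethyl-11-(triethylsilyloxy)pentadeca-5,13-dien-1-yne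
Conditions: TBSCl, imidazole, DMF, rt
Reagents that add atoms: tert-butylchlorodimethylsilane, CC(C)(C)[Si](C)(C)Cl
Why: Standard silylation of the only free hydroxyl; the bulkier silyl group at C5' is what allows the later selective release of the C12' oxygen.

Step 13
Reactants: 22 (4R,5E,10R)-4-(tert-butyldimethylsilyloxy)-6,10,14-trimethyl-11-(triethylsilyloxy)pentadeca-5,13-dien-1-yne
Product: 25 (2E,5R,6E,11R)-5-(tert-butyldimethylsilyloxy)-3,7,11,15-tetramethyl-12-(triethylsilyloxy)hexadeca-2,6,14-trien-1-ol, via alkenyldimethylalane 23 (not isolated), via lithium alkenylalanate 24 (not isolated)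
Conditions: Me3Al, Cp2ZrCl2 (25 mol %), CH2Cl2, 0 °C → rt; evaporate; n-BuLi, THF/hexane, −78 °C; (CH2O)n, −78 °C → rt; aq. potassium sodium tartrate
Reagents that add atoms: trimethylaluminium, C[Al](C)C; formaldehyde (as paraformaldehyde), C=O
Why: Negishi zirconium-catalysed carboalumination adds methyl and aluminium syn across the terminal alkyne with methyl on the internal carbon, and the derived alanate is hydroxymethylated with retention, giving the (E)-C2'=C3' allylic alcohol; silyl ethers and trisubstituted alkenes are inert to the reagent.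

Step 14
Reactants: 25 (2E,5R,6E,11R)-5-(tert-butyldimethylsilyloxy)-3,7,11,15-tetramethyl-12-(triethylsilyloxy)hexadeca-2,6,14-trien-1-ol
Product: 26 (2E,5R,6E,11R)-1-bromo-5-(tert-butyldimethylsilyloxy)-3,7,11,15-tetramethyl-12-(triethylsilyloxy)hexadeca-2,6,14-triene
Conditions: CBr4, PPh3, 2,6-lutidine, CH2Cl2, −20 → 0 °C; used crude
Reagents that add atoms: tetrabromomethane, BrC(Br)(Br)Br
Why: Appel bromination converts the primary allylic alcohol into the bromide by SN2 displacement under buffered, near-neutral conditions that should leave both silyl ethers and the alkene geometry intact.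

Step 15
Reactants: 26 (2E,5R,6E,11R)-1-bromo-5-(tert-butyldimethylsilyloxy)-3,7,11,15-tetramethyl-12-(triethylsilyloxy)hexadeca-2,6,14-triene
Product: 27 (4E,7R,8E,13R)-7-(tert-butyldimethylsilyloxy)-5,9,13,17-tetramethyl-14-(triethylsilyloxy)octadeca-4,8,16-trien-1-yne
Conditions: HC≡CMgBr (excess), CuBr·SMe2 (10 mol %), THF, 0 °C → rt
Reagents that add atoms: ethynylmagnesium bromide, C#C[Mg]Br
Why: Copper-catalysed allylic alkynylation: the acetylide displaces the primary bromide by SN2, since attack at the γ-carbon would create a quaternary centre, and the excess of acetylide suppresses double alkylation, so the skipped enyne should form with the (E)-alkene intact.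

Step 16
Reactants: 27 (4E,7R,8E,13R)-7-(tert-butyldimethylsilyloxy)-5,9,13,17-tetramethyl-14-(triethylsilyloxy)octadeca-4,8,16-trien-1-yne
Product: 28 (4E,7R,8E,13R)-7-(tert-butyldimethylsilyloxy)-5,9,13,17-tetramethyloctadeca-4,8,16-trien-1-yn-14-ol
Conditions: PPTS (cat.), MeOH/CH2Cl2, 0 °C
Reagents that add atoms: none
Why: Acid-catalysed methanolysis cleaves a triethylsilyl ether far faster than the bulkier tert-butyldimethylsilyl ether, so only the C12' hydroxyl is released.

Step 17
Reactants: 28 (4E,7R,8E,13R)-7-(tert-butyldimethylsilyloxy)-5,9,13,17-tetramethyloctadeca-4,8,16-trien-1-yn-14-ol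
Product: 29 (4E,7R,8E,13R)-7-(tert-butyldimethylsilyloxy)-5,9,13,17-tetramethyloctadeca-4,8,16-trien-1-yn-14-one
Conditions: Dess–Martin periodinane, NaHCO3, CH2Cl2, 0 °C → rt
Reagents that add atoms: none
Why: Buffered Dess–Martin oxidation converts both C12' epimers into the one β,γ-unsaturated ketone without acid or base that could move the alkene into conjugation or epimerise C11'.

Step 18
Reactants: 29 (4E,7R,8E,13R)-7-(tert-butyldimethylsilyloxy)-5,9,13,17-tetramethyloctadeca-4,8,16-trien-1-yn-14-one; 5 pentacarbonyl[(2E)-1-methoxybut-2-en-1-ylidene]chromium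
Product: 31 (2E,5R,6E,11R)-5-(tert-butyldimethylsilyloxy)-1-(2-hydroxy-5-methoxy-3-methylphenyl)-3,7,11,15-tetramethylhexadeca-2,6,14-trien-12-one, via arene tricarbonylchromium complex 30 (not isolated)
Conditions: 5 (1.5 equiv), degassed THF (0.05 M), 50 °C, Ar; then air, Et2O/MeCN, daylight, rt
Reagents that add atoms: none
Why: Thermal loss of one CO from 5 opens a site for the alkyne, which inserts into the Cr=C bond to give a vinylcarbene; CO insertion then gives a chromium-bound dienylketene, whose 6π-electrocyclic closure (C1–C6 bond) and keto–enol tautomerisation deliver the arene as its Cr(CO)3 complex 30, from which air releases the free phenol. This is the Dötz benzannulation of an alkenyl(alkoxy)carbene complex with a terminal alkyne, a formal [3+2+1] assembly in which the carbene carbon becomes C4 (OMe), the alkyne carbons C3 and C2, the CO ligand C1 (OH) and the propenyl carbons C5 and C6 (CH3). The only selectivity needed is the orientation of alkyne insertion: the unsubstituted alkyne carbon bonds to the carbene carbon and the substituted one ends up next to the CO-derived carbon, which places the chain ortho to OH; the large steric difference between H and the chain on a terminal alkyne secures this. No stereocentre is formed, and the neutral conditions should leave C5', C11', the β,γ-unsaturated ketone and the three trisubstituted alkenes untouched. The single CH2 between the alkyne and C2'=C3' rules out intramolecular cyclopropanation by the vinylcarbene, and an alkenyl complex in THF favours the phenol over cyclobutenone or furan products.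

Step 19
Reactants: 31 (2E,5R,6E,11R)-5-(tert-butyldimethylsilyloxy)-1-(2-hydroxy-5-methoxy-3-methylphenyl)-3,7,11,15-tetramethylhexadeca-2,6,14-trien-12-one
Product: 32 (2E,5R,6E,11R)-5-hydroxy-1-(2-hydroxy-5-methoxy-3-methylphenyl)-3,7,11,15-tetramethylhexadeca-2,6,14-trien-12-one
Conditions: HF·pyridine, pyridine, THF, 0 °C → rt
Reagents that add atoms: none
Why: Fluoride-mediated desilylation buffered with pyridine is close to neutral, so the allylic C5' alcohol should be released without ionisation and the ketone without conjugation or epimerisation.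

Compound list
1 | (E)-1-bromoprop-1-ene | C/C=C/Br | starting material
2 | chromium hexacarbonyl | O=C=[Cr](=C=O)(=C=O)(=C=O)(=C=O)=C=O | starting material
3 | (E)-prop-1-enyllithium (not isolated) | C/C=C/[Li] | intermediate
4 | lithium pentacarbonyl[(2E)-1-oxidobut-2-en-1-ylidene]chromate (not isolated) | [Li+].C/C=C/C([O-])=[Cr](=C=O)(=C=O)(=C=O)(=C=O)=C=O | intermediate
5 | pentacarbonyl[(2E)-1-methoxybut-2-en-1-ylidene]chromium | COC(/C=C/C)=[Cr](=C=O)(=C=O)(=C=O)(=C=O)=C=O | intermediate
6 | but-2-yn-1-ol | CC#CCO | starting material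
7 | (but-2-yn-1-yloxy)bis(2-methylpropyl)alane (not isolated) | CC#CCO[Al](CC(C)C)CC(C)C | intermediate
8 | [(2E)-4-{[bis(2-methylpropyl)alumanyl]oxy}but-2-en-2-yl]chloridobis(cyclopentadienyl)zirconium (not isolated; cyclopentadienyl rings drawn as single-bonded) | CC(C)C[Al](CC(C)C)OC/C=C(\C)[Zr](Cl)(C1C=CC=C1)C1C=CC=C1 | intermediate
9 | (E)-3-iodobut-2-en-1-ol | OC/C=C(\C)I | intermediate
10 | (S)-4-benzyl-3-propionyloxazolidin-2-one | CCC(=O)N1[C@@H](Cc2ccccc2)COC1=O | starting material
11 | sodium (Z)-enolate of 10 (not isolated) | [Na+].C/C=C(\[O-])N1[C@@H](Cc2ccccc2)COC1=O | intermediate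
12 | (S)-4-benzyl-3-[(2R)-2-methylpent-4-enoyl]oxazolidin-2-one | C=CC[C@@H](C)C(=O)N1[C@@H](Cc2ccccc2)COC1=O | intermediate
13 | (2R)-2-methylpent-4-en-1-ol | C=CC[C@@H](C)CO | intermediate
14 | (2R)-2-methylpent-4-enal | C=CC[C@@H](C)C=O | intermediate
15 | 2-[(2R)-pent-4-en-2-yl]oxirane (both epimers at the oxirane carbon) | C=CC[C@@H](C)C1CO1 | intermediate
16 | (4R)-4,8-dimethylnona-1,7-dien-5-ol (both C5 epimers) | C=CC[C@@H](C)C(O)CC=C(C)C | intermediate
17 | triethyl{[(4R)-4,8-dimethylnona-1,7-dien-5-yl]oxy}silane (both C5 epimers) | C=CC[C@@H](C)C(O[Si](CC)(CC)CC)CC=C(C)C | intermediate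
18 | 9-[(4R)-4,8-dimethyl-5-(triethylsilyloxy)non-7-en-1-yl]-9-borabicyclo[3.3.1]nonane (not isolated) | B1(CCC[C@@H](C)C(O[Si](CC)(CC)CC)CC=C(C)C)C2CCCC1CCC2 | intermediate
19 | (2E,7R)-3,7,11-trimethyl-8-(triethylsilyloxy)dodeca-2,10-dien-1-ol (both C8 epimers) | OC/C=C(\C)CCC[C@@H](C)C(O[Si](CC)(CC)CC)CC=C(C)C | intermediate
20 | (2E,7R)-3,7,11-trimethyl-8-(triethylsilyloxy)dodeca-2,10-dienal (both C8 epimers) | O=C/C=C(\C)CCC[C@@H](C)C(O[Si](CC)(CC)CC)CC=C(C)C | intermediate
21 | (4R,5E,10R)-6,10,14-trimethyl-11-(triethylsilyloxy)pentadeca-5,13-dien-1-yn-4-ol (both C11 epimers) | C#CC[C@@H](O)/C=C(\C)CCC[C@@H](C)C(O[Si](CC)(CC)CC)CC=C(C)C | intermediate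
22 | (4R,5E,10R)-4-(tert-butyldimethylsilyloxy)-6,10,14-trimethyl-11-(triethylsilyloxy)pentadeca-5,13-dien-1-yne (both C11 epimers) | C#CC[C@@H](O[Si](C)(C)C(C)(C)C)/C=C(\C)CCC[C@@H](C)C(O[Si](CC)(CC)CC)CC=C(C)C | intermediate
23 | dimethyl[(1E,4R,5E,10R)-4-(tert-butyldimethylsilyloxy)-2,6,10,14-tetramethyl-11-(triethylsilyloxy)pentadeca-1,5,13-trien-1-yl]alane (not isolated) | C[Al](C)/C=C(\C)C[C@@H](O[Si](C)(C)C(C)(C)C)/C=C(\C)CCC[C@@H](C)C(O[Si](CC)(CC)CC)CC=C(C)C | intermediate
24 | lithium butyl(dimethyl)alanate of 23 (not isolated) | [Li+].CCCC[Al-](C)(C)/C=C(\C)C[C@@H](O[Si](C)(C)C(C)(C)C)/C=C(\C)CCC[C@@H](C)C(O[Si](CC)(CC)CC)CC=C(C)C | intermediate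
25 | (2E,5R,6E,11R)-5-(tert-butyldimethylsilyloxy)-3,7,11,15-tetramethyl-12-(triethylsilyloxy)hexadeca-2,6,14-trien-1-ol (both C12 epimers) | OC/C=C(\C)C[C@@H](O[Si](C)(C)C(C)(C)C)/C=C(\C)CCC[C@@H](C)C(O[Si](CC)(CC)CC)CC=C(C)C | intermediate
26 | (2E,5R,6E,11R)-1-bromo-5-(tert-butyldimethylsilyloxy)-3,7,11,15-tetramethyl-12-(triethylsilyloxy)hexadeca-2,6,14-triene (both C12 epimers) | BrC/C=C(\C)C[C@@H](O[Si](C)(C)C(C)(C)C)/C=C(\C)CCC[C@@H](C)C(O[Si](CC)(CC)CC)CC=C(C)C | intermediate
27 | (4E,7R,8E,13R)-7-(tert-butyldimethylsilyloxy)-5,9,13,17-tetramethyl-14-(triethylsilyloxy)octadeca-4,8,16-trien-1-yne (both C14 epimers) | C#CC/C=C(\C)C[C@@H](O[Si](C)(C)C(C)(C)C)/C=C(\C)CCC[C@@H](C)C(O[Si](CC)(CC)CC)CC=C(C)C | intermediate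
28 | (4E,7R,8E,13R)-7-(tert-butyldimethylsilyloxy)-5,9,13,17-tetramethyloctadeca-4,8,16-trien-1-yn-14-ol (both C14 epimers) | C#CC/C=C(\C)C[C@@H](O[Si](C)(C)C(C)(C)C)/C=C(\C)CCC[C@@H](C)C(O)CC=C(C)C | intermediate
29 | (4E,7R,8E,13R)-7-(tert-butyldimethylsilyloxy)-5,9,13,17-tetramethyloctadeca-4,8,16-trien-1-yn-14-one | C#CC/C=C(\C)C[C@@H](O[Si](C)(C)C(C)(C)C)/C=C(\C)CCC[C@@H](C)C(=O)CC=C(C)C | intermediate
30 | tricarbonyl(η6-arene)chromium complex of 31 (not isolated; the dot stands for η6 bonding of the ring to chromium) | COc1cc(C)c(O)c(C/C=C(\C)C[C@@H](O[Si](C)(C)C(C)(C)C)/C=C(\C)CCC[C@@H](C)C(=O)CC=C(C)C)c1.O=C=[Cr](=C=O)=C=O | intermediate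
31 | (2E,5R,6E,11R)-5-(tert-butyldimethylsilyloxy)-1-(2-hydroxy-5-methoxy-3-methylphenyl)-3,7,11,15-tetramethylhexadeca-2,6,14-trien-12-one | COc1cc(C)c(O)c(C/C=C(\C)C[C@@H](O[Si](C)(C)C(C)(C)C)/C=C(\C)CCC[C@@H](C)C(=O)CC=C(C)C)c1 | intermediate
32 | (2E,5R,6E,11R)-5-hydroxy-1-(2-hydroxy-5-methoxy-3-methylphenyl)-3,7,11,15-tetramethylhexadeca-2,6,14-trien-12-one (CNP0256537.1) | COc1cc(C)c(O)c(C/C=C(\C)C[C@@H](O)/C=C(\C)CCC[C@@H](C)C(=O)CC=C(C)C)c1 | target

Total step count: 19. Longest linear sequence: 17 steps (steps 3 to 19, from imide 10); steps 1 and 2 supply the carbene complex 5 and the alkenyl iodide 9.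

Steps most likely to fail

1. Step 18 (key step). What may go wrong: alkyne insertion in the wrong orientation, diversion of the vinylketene into non-aromatic or two-alkyne products, or over-oxidation of the electron-rich phenol while chromium is removed. Fallback (from 26, back to the route at 32): the ring is not built but attached. 4-Methoxy-2-methylphenol is brominated with NBS to 2-bromo-4-methoxy-6-methylphenol F1. F1 is deprotonated and lithiated (n-BuLi, then t-BuLi, THF, −78 °C), transmetallated with CuBr·SMe2 and alkylated at carbon with allylic bromide 26 to give the ortho-allylated phenol F2. Silylation (TBSCl, imidazole) gives the aryl silyl ether F3, PPTS/MeOH releases the C12' alcohol F4, and buffered Dess–Martin oxidation gives the bis-silylated ketone F5. TBAF/AcOH then removes both tert-butyldimethylsilyl groups and gives target 32.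

2. Step 11. What may go wrong: poor facial selectivity of the catalysed allenylboration on a β,β-disubstituted enal, or leakage to the allenyl carbinol. Fallback (from 20, back at 21): the enal is propargylated without control (propargyl bromide, Zn, THF/aq. NH4Cl) to the C4-epimeric alcohol F6. F6 is then resolved by Sharpless kinetic resolution (Ti(OiPr)4, L-(+)-diisopropyl tartrate, t-BuOOH 0.6 equiv, 4 Å MS, CH2Cl2, −20 °C). The (4S)-alcohol is consumed as the epoxy alcohol F7, and the slow-reacting (4R)-alcohol 21 is recovered and rejoins the route.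

3. Step 15. What may go wrong: attack at the γ-carbon, double alkylation of the acetylide, or base-induced migration of the skipped enyne under Grignard conditions. Fallback (from 26, back at 27): the bromide is coupled with trimethylsilylacetylene through a copper acetylide under carbonate base (CuI, K2CO3, NaI, DMF, rt) to give the silyl-capped enyne F8. K2CO3/MeOH then removes the alkynyl silyl group and gives 27.

Further compounds
F1 | step 18 | 2-bromo-4-methoxy-6-methylphenol | COc1cc(C)c(O)c(Br)c1
F2 | step 18 | 2-[(2E,5R,6E,11R)-5-(tert-butyldimethylsilyloxy)-3,7,11,15-tetramethyl-12-(triethylsilyloxy)hexadeca-2,6,14-trien-1-yl]-4-methoxy-6-methylphenol | COc1cc(C)c(O)c(C/C=C(\C)C[C@@H](O[Si](C)(C)C(C)(C)C)/C=C(\C)CCC[C@@H](C)C(O[Si](CC)(CC)CC)CC=C(C)C)c1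
F3 | step 18 | tert-butyldimethylsilyl ether of phenol F2 | COc1cc(C)c(O[Si](C)(C)C(C)(C)C)c(C/C=C(\C)C[C@@H](O[Si](C)(C)C(C)(C)C)/C=C(\C)CCC[C@@H](C)C(O[Si](CC)(CC)CC)CC=C(C)C)c1
F4 | step 18 | (2E,5R,6E,11R)-5-(tert-butyldimethylsilyloxy)-1-[2-(tert-butyldimethylsilyloxy)-5-methoxy-3-methylphenyl]-3,7,11,15-tetramethylhexadeca-2,6,14-trien-12-ol | COc1cc(C)c(O[Si](C)(C)C(C)(C)C)c(C/C=C(\C)C[C@@H](O[Si](C)(C)C(C)(C)C)/C=C(\C)CCC[C@@H](C)C(O)CC=C(C)C)c1
F5 | step 18 | (2E,5R,6E,11R)-5-(tert-butyldimethylsilyloxy)-1-[2-(tert-butyldimethylsilyloxy)-5-methoxy-3-methylphenyl]-3,7,11,15-tetramethylhexadeca-2,6,14-trien-12-one | COc1cc(C)c(O[Si](C)(C)C(C)(C)C)c(C/C=C(\C)C[C@@H](O[Si](C)(C)C(C)(C)C)/C=C(\C)CCC[C@@H](C)C(=O)CC=C(C)C)c1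
F6 | step 11 | (5E,10R)-6,10,14-trimethyl-11-(triethylsilyloxy)pentadeca-5,13-dien-1-yn-4-ol, both C4 epimers | C#CCC(O)/C=C(\C)CCC[C@@H](C)C(O[Si](CC)(CC)CC)CC=C(C)C
F7 | step 11 | (1S)-1-[(2R,3R)-3-methyl-3-{(4R)-4,8-dimethyl-5-(triethylsilyloxy)non-7-en-1-yl}oxiran-2-yl]but-3-yn-1-ol | C#CC[C@H](O)[C@H]1O[C@]1(C)CCC[C@@H](C)C(O[Si](CC)(CC)CC)CC=C(C)C
F8 | step 15 | (4E,7R,8E,13R)-7-(tert-butyldimethylsilyloxy)-5,9,13,17-tetramethyl-14-(triethylsilyloxy)-1-(trimethylsilyl)octadeca-4,8,16-trien-1-yne | C[Si](C)(C)C#CC/C=C(\C)C[C@@H](O[Si](C)(C)C(C)(C)C)/C=C(\C)CCC[C@@H](C)C(O[Si](CC)(CC)CC)CC=C(C)C
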